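Readings and results were computed with made-up constants, noise included.

The constants of the steps were unknown when the meeting opened, and the chair asked what could be said of the new flasks without them.

| flask | starting material | partner | remark | time |
|---|---|---|---|---|
| west | 0.20 mM | 0.14 mM | run made earlier |  |
| south-east | 0.20 mM | 0.31 mM | run made earlier |  |
| dawn | 0.20 mM | 0.240 mM |  | 30 min |
| dusk | 0.20 mM | 0.300 mM |  | 30 min |
| winter | 0.20 mM | 0.500 mM |  | 30 min |

- west (time / min: single product / %): 2.00: 54.3; 6.00: 54.8; 10.0: 56.0; 15.0: 54.5; 25.0: 55.5; 30.0: 54.3
- south-east (time / min: single product / %): 5.00: 92.4; 10.0: 91.4; 15.0: 92.1; 20.0: 92.5; 25.0: 91.3; 30.0: 90.7

(standard deviation of a reading: 0.5 percentage points)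

- how much single product is there at the end, in percent of the starting material charged: for each flask in turn (dawn, dusk, winter)

- what may be going on: starting material + partner -> single product + by-product; partner + single product -> double product + by-product; partner -> decomposed reagent

The first speaker noted that the west readings hold level at a mean of 54.9% of single product, less than the 0.700 equivalents of partner charged. She took the gap to be partner lost to decomposition.

The second speaker wrote the two uses of partner as k·A·P for the first step and d·P for decomposition, with A and P the concentrations of starting material and partner, and k and d the unknown constants. In the ratio of the two rates P cancels, and integrating gives V = w·u·S. Here V is the decomposed reagent, S the starting material charged, u = ln(S/A), and w = d/(k·S).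

He called w the waste number: partner decomposed per unit of u, a selectivity factor turned upside down. Setting double product aside in west, he read w = 0.190.

For dawn, the meeting assumed the flask stops level as west does and again set aside the partner taken up by double product, so the equivalents charged equal the share converted plus w·u. One correction from a trial u of 2 gave u = 1.86, so single and double product together come to 84.5%. That is our own reckoning of both products together, and it stands above the dawn value of the forecast, which gave 83%, 91.5% and 89% of single product on the ground that “the final yield depends on how the partner was divided”.

The flasks give 82.9%, 91.1% and 88.4% of single product at dawn, dusk and winter.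

    starting material + partner → single product + by-product (k = 310 M⁻¹ s⁻¹)
    partner + single product → double product + by-product (k = 5.60 M⁻¹ s⁻¹)
    partner → decomposed reagent (k = 0.0110 s⁻¹)

Dawn also holds 1.84% of double product at 30.0 min, so the two products together make 84.7% against the 84.5% reckoned. With the 15.2% of starting material left at dawn, w gives 0.0714 mM of decomposed reagent, and dawn stands at 0.0668 mM. With the 5.37% left at dusk, the same w gives 0.111 mM, and dusk stands at 0.104 mM.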